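The target's two ring stereocenters carry opposite descriptors, so it is the meso (6S,6'R) isomer of ε,ε-carotene-3,3'-dione, and both antipodes of one end group are needed; a racemic ring closure therefore wastes nothing. Everything rests on the cation–olefin cyclization of pseudoionone, an acyclic C13 trienone: protonation of the prenyl terminus gives the tertiary cation at C1 (the gem-dimethyl ring carbon), which the dienone traps through C6, closing the trimethylcyclohexene end ring (C1–C6 bond, C4=C5 alkene, C3 methylene for later oxidation) in one operation. Chain extension, C3 oxidation and a reagent-controlled reduction split the racemate into 6R and 6S series, which are joined stepwise through a C10 bis-ylide; no ring is closed afterwards.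

Key step: step 1

Remark: end-ring atoms are numbered as in carotenoids (C1 = CMe2, C2 = CH2, C3 = C=O, C4 = CH=, C5 = C(CH3)=, C6 = CH carrying the chain; primes for the second half). Commercial pseudoionone is a 5E/5Z mixture, and both isomers are assumed to converge on the same cation and product.

Step 1
Reactants: 1 pseudoionone ((3E,5E)-6,10-dimethylundeca-3,5,9-trien-2-one)
Product: 2 (±)-α-ionone ((E)-4-(2,6,6-trimethylcyclohex-2-en-1-yl)but-3-en-2-one, racemate)
Conditions: 85% H3PO4, 30 °C
Reagents that add atoms: none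
Why: Acid-mediated cation–olefin cyclization: Markovnikov protonation of the isolated C1=C2 alkene gives the tertiary C1 cation, C6 of the dienone attacks it to form the C1–C6 bond beside the quaternary carbon, and the tertiary C5 cation loses the C4 proton to give the C4=C5 alkene. This is the classical pseudoionone-to-ionone ring closure of terpenoid chemistry, a 6-endo-trig closure with respect to the C5=C6 alkene through a chair-like fold. The one new stereocenter, C6, has no controlling element and is formed as the racemate by design, since the meso target consumes both antipodes equally; the 6R antipode carries the ring that ends as C1'–C6', and the antipodes are parted in step 4. The step needs α over β regiochemistry of proton loss (C4–H, not C6–H), which phosphoric acid secures kinetically whereas stronger acids equilibrate to the conjugated β isomer, and 6-endo over 5-exo attack, which the polarized dienone secures by placing the nucleophilic carbon at C6 and the charge at tertiary C5. Both 5E and 5Z pseudoionone should converge on the same product.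

Step 2
Reactants: 2 (±)-α-ionone; 3 diethyl (cyanomethyl)phosphonate
Product: 5 rac-(2E,4E)-3-methyl-5-(2,6,6-trimethylcyclohex-2-en-1-yl)penta-2,4-dienenitrile, via phosphonate carbanion 4 (not isolated)
Conditions: NaH, THF, 0 °C → rt; silica gel chromatography to remove the minor 2Z isomer
Reagents that add atoms: none
Why: Horner–Wadsworth–Emmons olefination of the side-chain methyl ketone by the stabilized cyanomethylphosphonate anion should give mainly the 2E (9E) dienenitrile; the material is racemic, so exposure of the acidic C6–H to base is harmless at this stage.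

Step 3
Reactants: 5 rac-(2E,4E)-3-methyl-5-(2,6,6-trimethylcyclohex-2-en-1-yl)penta-2,4-dienenitrile
Product: 7 rac-(2E,4E)-3-methyl-5-(2,6,6-trimethyl-4-oxocyclohex-2-en-1-yl)penta-2,4-dienenitrile, via allylic peroxide 6 (not isolated)
Conditions: t-BuOOH (70% in water, 5 equiv), Rh2(cap)4 (1 mol%), 1,2-dichloroethane, 40 °C
Reagents that add atoms: tert-butyl hydroperoxide, CC(C)(C)OO
Why: Kharasch–Sosnovsky-type allylic C–H oxidation: the tert-butylperoxy radical abstracts hydrogen at C3, the only secondary allylic ring position, the allyl radical is capped at C3 as the mixed peroxide, and this collapses to the enone; the doubly allylic C6–H is tertiary and shielded by the gem-dimethyl carbon, and α-ionone-type rings are known to oxidize at this methylene.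

Step 4
Reactants: 7 rac-(2E,4E)-3-methyl-5-(2,6,6-trimethyl-4-oxocyclohex-2-en-1-yl)penta-2,4-dienenitrile
Product: 8 (2E,4E)-5-[(1R,4R)-4-hydroxy-2,6,6-trimethylcyclohex-2-en-1-yl]-3-methylpenta-2,4-dienenitrile (3R,6R; 3,6-trans); 9 (2E,4E)-5-[(1S,4R)-4-hydroxy-2,6,6-trimethylcyclohex-2-en-1-yl]-3-methylpenta-2,4-dienenitrile (3R,6S; 3,6-cis)
Conditions: (S)-2-methyl-CBS-oxazaborolidine (0.2 equiv), catecholborane (1.5 equiv), toluene, −78 °C; MeOH quench, dilute aq. NaOH wash; diastereomers 8 and 9 separated on silica gel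
Reagents that add atoms: none
Why: Corey–Bakshi–Shibata reduction (1,2-selective) used as a divergent reaction on the racemate: the catalyst should deliver hydride to the same face of the C3 carbonyl in both antipodes (alkenyl arm as the large group, 3R expected by analogy with cyclohex-2-enones), so the C6 antipodes become separable diastereomers; the catalyst-set C3 center also masks the base-sensitive enone for the Wittig steps and is erased in step 11.

Step 5
Reactants: 8 (2E,4E)-5-[(1R,4R)-4-hydroxy-2,6,6-trimethylcyclohex-2-en-1-yl]-3-methylpenta-2,4-dienenitrile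
Product: 11 (2E,4E)-5-[(1R,4R)-4-hydroxy-2,6,6-trimethylcyclohex-2-en-1-yl]-3-methylpenta-2,4-dienal, via aldimine 10 (not isolated)
Conditions: DIBAL-H (2.5 equiv), CH2Cl2, −78 → −40 °C; then wet silica gel, 0 °C
Reagents that add atoms: water, O
Why: Partial reduction of the conjugated nitrile by DIBAL-H stops at the N-aluminated aldimine, which is hydrolysed on work-up to the dienal; the hydroxyl is carried as its aluminium alkoxide and no base able to epimerize C6 is present.

Step 6
Reactants: 9 (2E,4E)-5-[(1S,4R)-4-hydroxy-2,6,6-trimethylcyclohex-2-en-1-yl]-3-methylpenta-2,4-dienenitrile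
Product: 13 (2E,4E)-5-[(1S,4R)-4-hydroxy-2,6,6-trimethylcyclohex-2-en-1-yl]-3-methylpenta-2,4-dienal, via aldimine 12 (not isolated)
Conditions: DIBAL-H (2.5 equiv), CH2Cl2, −78 → −40 °C; then wet silica gel, 0 °C
Reagents that add atoms: water, O
Why: Same DIBAL-H half-reduction of the conjugated nitrile as in step 5, applied to the 6S series; C6 is not touched.

Step 7
Reactants: 14 (2E,4E,6E)-2,7-dimethylocta-2,4,6-trienedial
Product: 15 (2E,4E,6E)-2,7-dimethylocta-2,4,6-triene-1,8-diol
Conditions: NaBH4, MeOH–CH2Cl2, 0 °C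
Reagents that add atoms: none
Why: Sodium borohydride 1,2-reduction of both conjugated aldehyde groups should give the bis-allylic diol without touching the triene.

Step 8
Reactants: 15 (2E,4E,6E)-2,7-dimethylocta-2,4,6-triene-1,8-diol
Product: 16 [(2E,4E,6E)-2,7-dimethylocta-2,4,6-triene-1,8-diyl]bis(triphenylphosphonium) dibromide
Conditions: PPh3·HBr (2.1 equiv), MeOH, rt, dark
Reagents that add atoms: triphenylphosphine hydrobromide, [Br-].[PH+](c1ccccc1)(c1ccccc1)c1ccccc1
Why: Acid-promoted allylic substitution of both primary allylic hydroxyls by triphenylphosphine through the delocalized trienyl cation, the standard preparation of polyenyl Wittig salts, should give the all-E bis-phosphonium salt.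

Step 9
Reactants: 13 (2E,4E)-5-[(1S,4R)-4-hydroxy-2,6,6-trimethylcyclohex-2-en-1-yl]-3-methylpenta-2,4-dienal; 16 bis-phosphonium dibromide (4 equiv)
Product: 18 [(2E,4E,6E,8E,10E,12E)-13-[(1S,4R)-4-hydroxy-2,6,6-trimethylcyclohex-2-en-1-yl]-2,7,11-trimethyltrideca-2,4,6,8,10,12-hexaen-1-yl]triphenylphosphonium bromide, via mono-ylide 17 (not isolated)
Conditions: NaOMe (1.0 equiv relative to 13, added slowly), MeOH–CH2Cl2, −20 → 0 °C, dark; chromatography (CH2Cl2–MeOH), excess 16 recovered
Reagents that add atoms: none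
Why: Wittig olefination of the dienal with the semi-stabilized allylic ylide forms the C11=C12 bond; the large excess of bis-salt and a single equivalent of base should confine reaction to one terminus, the low temperature protects C6, and any 11Z isomer converges in step 10.

Step 10
Reactants: 18 C25 phosphonium bromide (6S end); 11 (2E,4E)-5-[(1R,4R)-4-hydroxy-2,6,6-trimethylcyclohex-2-en-1-yl]-3-methylpenta-2,4-dienal
Product: 20 (3R,6S,3'R,6'R)-ε,ε-carotene-3,3'-diol (all-E), via C25 ylide 19 (not isolated)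
Conditions: NaOMe (1.1 equiv), MeOH–CH2Cl2, −20 °C → rt, dark; then EtOH, reflux, N2 (Z → E equilibration)
Reagents that add atoms: none
Why: The second Wittig olefination joins the 6'R end to the 6S half and completes the C40 skeleton; thermal equilibration should convert the hindered 11Z/11'Z bonds to all-E, and both C6 centers stay as sorted in step 4.

Step 11
Reactants: 20 (3R,6S,3'R,6'R)-ε,ε-carotene-3,3'-diol
Product: 21 (6S,6'R)-ε,ε-carotene-3,3'-dione (all-E, meso; the target)
Conditions: activated MnO2 (excess), CH2Cl2, rt, N2, dark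
Reagents that add atoms: none
Why: Manganese dioxide oxidizes both secondary allylic carbinols to the conjugated enones under neutral heterogeneous conditions, so the base-labile C6–H centers should not epimerize; removal of the two auxiliary C3 centers leaves the meso (6S,6'R) dione.

Compound list
1 | pseudoionone, (3E,5E)-6,10-dimethylundeca-3,5,9-trien-2-one | CC(=O)/C=C/C=C(\C)CCC=C(C)C | starting material
2 | (±)-α-ionone, (E)-4-(2,6,6-trimethylcyclohex-2-en-1-yl)but-3-en-2-one (racemate) | CC(=O)/C=C/C1C(C)=CCCC1(C)C | intermediate (isolated)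
3 | diethyl (cyanomethyl)phosphonate | CCOP(=O)(CC#N)OCC | starting material
4 | sodium salt of the carbanion of 3 (sodium cyano(diethoxyphosphoryl)methanide) | [Na+].CCOP(=O)([CH-]C#N)OCC | intermediate (not isolated)
5 | rac-(2E,4E)-3-methyl-5-(2,6,6-trimethylcyclohex-2-en-1-yl)penta-2,4-dienenitrile | N#C/C=C(C)/C=C/C1C(C)=CCCC1(C)C | intermediate (isolated)
6 | rac-(2E,4E)-5-[4-(tert-butylperoxy)-2,6,6-trimethylcyclohex-2-en-1-yl]-3-methylpenta-2,4-dienenitrile (diastereomer mixture) | N#C/C=C(C)/C=C/C1C(C)=CC(OOC(C)(C)C)CC1(C)C | intermediate (not isolated)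
7 | rac-(2E,4E)-3-methyl-5-(2,6,6-trimethyl-4-oxocyclohex-2-en-1-yl)penta-2,4-dienenitrile | N#C/C=C(C)/C=C/C1C(C)=CC(=O)CC1(C)C | intermediate (isolated)
8 | (2E,4E)-5-[(1R,4R)-4-hydroxy-2,6,6-trimethylcyclohex-2-en-1-yl]-3-methylpenta-2,4-dienenitrile (3R,6R; trans) | N#C/C=C(C)/C=C/[C@H]1C(C)=C[C@H](O)CC1(C)C | intermediate (isolated)
9 | (2E,4E)-5-[(1S,4R)-4-hydroxy-2,6,6-trimethylcyclohex-2-en-1-yl]-3-methylpenta-2,4-dienenitrile (3R,6S; cis) | N#C/C=C(C)/C=C/[C@@H]1C(C)=C[C@H](O)CC1(C)C | intermediate (isolated)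
10 | (2E,4E)-5-[(1R,4R)-4-hydroxy-2,6,6-trimethylcyclohex-2-en-1-yl]-3-methylpenta-2,4-dien-1-imine | N=C/C=C(C)/C=C/[C@H]1C(C)=C[C@H](O)CC1(C)C | intermediate (not isolated)
11 | (2E,4E)-5-[(1R,4R)-4-hydroxy-2,6,6-trimethylcyclohex-2-en-1-yl]-3-methylpenta-2,4-dienal | O=C/C=C(C)/C=C/[C@H]1C(C)=C[C@H](O)CC1(C)C | intermediate (isolated)
12 | (2E,4E)-5-[(1S,4R)-4-hydroxy-2,6,6-trimethylcyclohex-2-en-1-yl]-3-methylpenta-2,4-dien-1-imine | N=C/C=C(C)/C=C/[C@@H]1C(C)=C[C@H](O)CC1(C)C | intermediate (not isolated)
13 | (2E,4E)-5-[(1S,4R)-4-hydroxy-2,6,6-trimethylcyclohex-2-en-1-yl]-3-methylpenta-2,4-dienal | O=C/C=C(C)/C=C/[C@@H]1C(C)=C[C@H](O)CC1(C)C | intermediate (isolated)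
14 | (2E,4E,6E)-2,7-dimethylocta-2,4,6-trienedial | O=C/C(C)=C/C=C/C=C(C)/C=O | starting material
15 | (2E,4E,6E)-2,7-dimethylocta-2,4,6-triene-1,8-diol | OC/C(C)=C/C=C/C=C(C)/CO | intermediate (isolated)
16 | [(2E,4E,6E)-2,7-dimethylocta-2,4,6-triene-1,8-diyl]bis(triphenylphosphonium) dibromide | c1ccccc1[P+](c1ccccc1)(c1ccccc1)C/C(C)=C/C=C/C=C(C)/C[P+](c1ccccc1)(c1ccccc1)c1ccccc1.[Br-].[Br-] | intermediate (isolated)
17 | mono-ylide of 16 (phosphonium ylide at one terminus, bromide) | c1ccccc1[P+](c1ccccc1)(c1ccccc1)[CH-]/C(C)=C/C=C/C=C(C)/C[P+](c1ccccc1)(c1ccccc1)c1ccccc1.[Br-] | intermediate (not isolated)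
18 | [(2E,4E,6E,8E,10E,12E)-13-[(1S,4R)-4-hydroxy-2,6,6-trimethylcyclohex-2-en-1-yl]-2,7,11-trimethyltrideca-2,4,6,8,10,12-hexaen-1-yl]triphenylphosphonium bromide | CC1=C[C@H](O)CC(C)(C)[C@@H]1/C=C/C(C)=C/C=C/C(C)=C/C=C/C=C(C)/C[P+](c1ccccc1)(c1ccccc1)c1ccccc1.[Br-] | intermediate (isolated)
19 | ylide of 18 | CC1=C[C@H](O)CC(C)(C)[C@@H]1/C=C/C(C)=C/C=C/C(C)=C/C=C/C=C(C)/[CH-][P+](c1ccccc1)(c1ccccc1)c1ccccc1 | intermediate (not isolated)
20 | (3R,6S,3'R,6'R)-ε,ε-carotene-3,3'-diol (all-E) | CC1=C[C@H](O)CC(C)(C)[C@@H]1/C=C/C(C)=C/C=C/C(C)=C/C=C/C=C(C)/C=C/C=C(C)/C=C/[C@H]1C(C)=C[C@H](O)CC1(C)C | intermediate (isolated)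
21 | (6S,6'R)-ε,ε-carotene-3,3'-dione (all-E, meso) | CC1=CC(=O)CC(C)(C)[C@@H]1/C=C/C(C)=C/C=C/C(C)=C/C=C/C=C(C)/C=C/C=C(C)/C=C/[C@H]1C(C)=CC(=O)CC1(C)C | target

Total step count: 11. Longest linear sequence: 8 steps (1, 2, 3, 4, 6, 9, 10, 11).

Steps most likely to fail

Step 4. Catalyst control may be eroded in the antipode whose own facial bias (the axial C1 methyl) opposes the catalyst; some 3S carbinol of the other C6 series would then travel with each diastereomer, and the 6R and 6S series would leak into each other. The fallback sets out from 7 and comes back at 8 and 9. Luche reduction (NaBH4, CeCl3, MeOH) gives the carbinol as the mixture of all four stereoisomers F1. Lipase-catalysed acetylation (Pseudomonas lipase, vinyl acetate), expected to esterify only the 3R carbinols, gives the (3R,6R) acetate F2 and the (3R,6S) acetate F3. These are separated by chromatography from each other and from the unreacted (3S,6S) carbinol F4 and (3S,6R) carbinol F5. Methanolysis (K2CO3, MeOH) of the (3R,6R) acetate gives 8 and of the (3R,6S) acetate gives 9; the two unreacted carbinols are re-oxidized (MnO2) to 7 and recycled.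

Step 3. Hydrogen abstraction at the doubly allylic C6–H, or radical attack on the dienenitrile, may compete with oxidation at C3. The fallback sets out from 2 and comes back at 7. The same oxidation is run on the simpler enone 2 to give rac-3-oxo-α-ionone F6. The ring carbonyl is masked as its 1,3-dioxolane F7 (ethylene glycol, HC(OEt)3, cat. TsOH, rt; the ring carbonyl is expected to ketalize before the side-chain ketone). Olefination with 3 (NaH, THF) gives the ketal nitrile F8, and mild acid hydrolysis (PPTS, aqueous acetone) returns 7.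

Step 9. Double olefination of the bis-salt, or poor separation of the ionic products, may spoil the stepwise union. The fallback sets out from 11, 13 and 16 and comes back at 20. The bis-ylide of 16 (2 equiv NaOMe) is treated in one pot with an equimolar mixture of 13 and 11. The statistical mixture should contain 20 together with the two C2-symmetric diols, the (3R,6S,3'R,6'S) diol F9 and the (3R,6R,3'R,6'R) diol F10. These are diastereomers of 20 because of the C3 centers and are removed by preparative HPLC before step 11.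

Further compounds
F1 | step 4 | (2E,4E)-5-(4-hydroxy-2,6,6-trimethylcyclohex-2-en-1-yl)-3-methylpenta-2,4-dienenitrile, mixture of the four stereoisomers | N#C/C=C(C)/C=C/C1C(C)=CC(O)CC1(C)C
F2 | step 4 | (1R,4R)-4-[(1E,3E)-4-cyano-3-methylbuta-1,3-dien-1-yl]-3,5,5-trimethylcyclohex-2-en-1-yl acetate (acetate of 8) | N#C/C=C(C)/C=C/[C@H]1C(C)=C[C@H](OC(C)=O)CC1(C)C
F3 | step 4 | (1R,4S)-4-[(1E,3E)-4-cyano-3-methylbuta-1,3-dien-1-yl]-3,5,5-trimethylcyclohex-2-en-1-yl acetate (acetate of 9) | N#C/C=C(C)/C=C/[C@@H]1C(C)=C[C@H](OC(C)=O)CC1(C)C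
F4 | step 4 | (2E,4E)-5-[(1S,4S)-4-hydroxy-2,6,6-trimethylcyclohex-2-en-1-yl]-3-methylpenta-2,4-dienenitrile (3S,6S; enantiomer of 8) | N#C/C=C(C)/C=C/[C@@H]1C(C)=C[C@@H](O)CC1(C)C
F5 | step 4 | (2E,4E)-5-[(1R,4S)-4-hydroxy-2,6,6-trimethylcyclohex-2-en-1-yl]-3-methylpenta-2,4-dienenitrile (3S,6R; enantiomer of 9) | N#C/C=C(C)/C=C/[C@H]1C(C)=C[C@@H](O)CC1(C)C
F6 | step 3 | rac-3-oxo-α-ionone, (E)-4-(2,6,6-trimethyl-4-oxocyclohex-2-en-1-yl)but-3-en-2-one | CC(=O)/C=C/C1C(C)=CC(=O)CC1(C)C
F7 | step 3 | rac-(E)-4-(7,9,9-trimethyl-1,4-dioxaspiro[4.5]dec-6-en-8-yl)but-3-en-2-one (ring dioxolane of F6) | CC(=O)/C=C/C1C(C)=CC2(OCCO2)CC1(C)C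
F8 | step 3 | rac-(2E,4E)-3-methyl-5-(7,9,9-trimethyl-1,4-dioxaspiro[4.5]dec-6-en-8-yl)penta-2,4-dienenitrile (ring dioxolane of 7) | N#C/C=C(C)/C=C/C1C(C)=CC2(OCCO2)CC1(C)C
F9 | step 9 | (3R,6S,3'R,6'S)-ε,ε-carotene-3,3'-diol | CC1=C[C@H](O)CC(C)(C)[C@@H]1/C=C/C(C)=C/C=C/C(C)=C/C=C/C=C(C)/C=C/C=C(C)/C=C/[C@@H]1C(C)=C[C@H](O)CC1(C)C
F10 | step 9 | (3R,6R,3'R,6'R)-ε,ε-carotene-3,3'-diol | CC1=C[C@H](O)CC(C)(C)[C@H]1/C=C/C(C)=C/C=C/C(C)=C/C=C/C=C(C)/C=C/C=C(C)/C=C/[C@H]1C(C)=C[C@H](O)CC1(C)C
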